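Late in the green and amber runs, monomer in chains has fallen well below its highest reading, and I start there to decide when the next flask has to be stopped.

| flask | free monomer | initiator | remark | time |
|---|---|---|---|---|
| green | 1.2 M | 17 mM | run made earlier |  |
| grey | 1.9 M | 17 mM | run made earlier |  |
| amber | 0.87 M | 26 mM | run made earlier |  |
| flask | 0.87 M | 17 mM |  | 12 h |

| run | time / h | monomer in chains / % |
|---|---|---|
| green | 0.250 | 27.8 |
| green | 0.667 | 48.5 |
| green | 2.00 | 55.4 |
| green | 5.00 | 34.1 |
| green | 15.0 | 28.1 |
| grey | 0.250 | 27.2 |
| grey | 0.667 | 51.1 |
| grey | 2.00 | 67.9 |
| grey | 5.00 | 58.3 |
| grey | 15.0 | 47.3 |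
| amber | 0.250 | 33.1 |
| amber | 0.667 | 53.1 |
| amber | 2.00 | 45.9 |
| amber | 5.00 | 29.6 |
| amber | 15.0 | 28.5 |

(each reading ± 0.5 percentage points)

1. time, not beyond 12 h, at which the flask holds most monomer in chains
2. the amount of monomer in chains, in percent of the free monomer charged, at that time
3. the first time at which monomer in chains reaches 25 %, in the same percent

- a reading or a percentage of monomer in chains counts all its forms, free or not

At 15.0 h the green run reads 28.1 % and the amber run 28.5 %, although their charges differ. Their mean, 28.3 %, I call the late share: the percentage of the free monomer charged that I expect still in chains late in such a run. The grey run, with the largest charge of free monomer, stays higher at 47.3 %, so I hold the late share to charges like the other two.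

The flask takes its free monomer from amber and its initiator from green, so I commit to the late share at 12 h. Amber's highest reading, 53.1 % at 0.667 h, stands 25 percentage points above that share. My decision is therefore to keep the flask's charge and stop it near its peak, not leave it standing.

The forecast expects 49 % at 1.1 h and the 25 % level at 0.22 h. Its grounds are that “monomer enters chains quickly, then chains slowly lose material”. It then has the flask decay towards roughly 21 %, and there it differs from my late share.

The flask gives 50.2 % at 1.10 h and reaches 25 % at 0.216 h, within the margins of the forecast.

    2 growing radical → dead chain (k = 4.00 × 10⁶ /M/s)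
    free monomer → decomposition product (k = 1.40 × 10⁻⁶ /s)
    crystals ⇌ monomer in chains, rate k3*(cs3 - [monomer in chains]) while solid is left; crystals form when [monomer in chains] > cs3 (solubility = 0.400 M, k = 0.0270 /s)
    initiator → 2 initiating radical (k = 9.80 × 10⁻⁵ /s)
    free monomer + initiating radical → growing radical + monomer in chains (k = 13000 /M/s)
    free monomer + growing radical → monomer in chains + growing radical, rate k6*[growing radical]*[free monomer] (k = 640 /M/s)
    monomer in chains ⇌ isomer of the product (K = 2.50, k = 2.20 × 10⁻⁴ /s)

The forecast and I part on the tail, which comes after these answers: at 12.0 h the flask holds 28.5 % in chains and 71.2 % as isomer of the product. The relaxation half-life between dissolved monomer in chains and the isomer by this step alone, both ways together, is 0.625 h, shorter than 12 h, and at 12.0 h this flask holds 2.50 times as much isomer as monomer in chains, against an equilibrium constant of 2.5 for that step (thermodynamic control).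

The neighbour flask with 0.0043 M of initiator keeps 2.11 % as free monomer at the end, so the late share of the rest gives 27.7 %. That neighbour flask holds 27.9 % in chains at the end.

All runs were generated by integration on assumed constants; noise was put on by code.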